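**Retrosynthetic overview**

1. Locants: C1 (ester carbinol), C2=C3 (methyl on C3), C4, C5, C6 (ring-fusion carbinol), C7 (isopropyl), C8, C9, C10 (ring-fusion quaternary carbon with methyl); seven-membered ring = C1–C6 + C10, five-membered ring = C6–C10. The plan rests on the two-carbon bridge C4–C5, the only part of the seven-membered ring without a functional group, lying between allylic C4 and the methylene on carbinol C6.
2. Target ⇒ anisoylation, desilylation and desulfonylation of a C5-phenylsulfonyl bicycle ⇒ C4–C5 bond: the C5 carbanion of a β-hydroxy sulfone (as its alkoxide) is alkylated by a Z-allylic chloride at C4. This closes the seven-membered ring, last.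
3. β-Hydroxy sulfone ⇒ C5–C6 bond from LiCH2SO2Ph and a C6 ketone; C1–C10 bond (with the C1 and C10 stereocentres) from an aldol reaction of a regiodefined cyclopentanone enolate with a Z-enal.
4. Enolate ⇒ enol formate ⇒ cyclopentenecarbaldehyde ⇒ (S)-limonene by ozonolysis and aldol ring contraction (five-membered ring formed first, C7 from the chiral pool); Z-enal ⇒ prop-2-yn-1-ol by anti-carbomagnesiation.

Key step: step 13

Remark: these locants are used throughout; α is the face of the five-membered ring opposite to the C7 isopropyl group and β the face that carries it; the azulene locants in the names map as 3 = C7, 3a = C6, 4 = C5, 8 = C1, 8a = C10.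

**Route**

Step 1
Reactants: 1 (S)-limonene [(4S)-1-methyl-4-(prop-1-en-2-yl)cyclohex-1-ene]
Product: 2 (S)-p-menth-1-ene [(4S)-1-methyl-4-(propan-2-yl)cyclohex-1-ene]
Conditions: H2 (1 atm, 1 equiv), PtO2 (cat.), EtOH, rt
Reagents that add atoms: none
Why: Chemoselective catalytic hydrogenation, in which the 1,1-disubstituted isopropenyl alkene is reduced much faster than the trisubstituted ring alkene and the stereocentre is not touched.

Step 2
Reactants: 2 (S)-p-menth-1-ene
Product: 4 (3S)-6-oxo-3-(propan-2-yl)heptanal, via ozonide 3 (not isolated)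
Conditions: O3, CH2Cl2, −78 °C; PPh3, −78 °C → rt
Reagents that add atoms: ozone, O=[O+][O-]
Why: Ozonolysis with reductive work-up cleaves the ring alkene to a methyl ketone and an aldehyde; the stereocentre is β to the aldehyde and cannot epimerise.

Step 3
Reactants: 4 (3S)-6-oxo-3-(propan-2-yl)heptanal
Product: 5 (5R)-2-methyl-5-(propan-2-yl)cyclopent-1-ene-1-carbaldehyde
Conditions: piperidine (cat.), AcOH (cat.), toluene, reflux, Dean–Stark
Reagents that add atoms: none
Why: Amine-catalysed intramolecular aldol condensation, in which the enamine of the aldehyde attacks the methyl ketone to close the five-membered ring and dehydration gives the conjugated enal with the stereocentre (the future C7) at a non-enolisable position.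

Step 4
Reactants: 5 (5R)-2-methyl-5-(propan-2-yl)cyclopent-1-ene-1-carbaldehyde
Product: 6 (5R)-2-methyl-5-(propan-2-yl)cyclopent-1-en-1-yl formate
Conditions: 30% H2O2, bis(2-nitrophenyl) diselenide (cat.), CH2Cl2, rt
Reagents that add atoms: hydrogen peroxide, OO
Why: Baeyer–Villiger oxidation of an α,β-unsaturated aldehyde by the areneperseleninic acid formed in the flask, in which the alkenyl group migrates to oxygen, so the enol formate fixes the later enolate double bond at C6=C10 without exposing the C7 hydrogen to an enolisable free ketone.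

Step 5
Reactants: 7 prop-2-yn-1-ol
Product: 9 (2Z)-3-iodo-2-methylprop-2-en-1-ol, via alkenylmagnesium alkoxide 8 (not isolated)
Conditions: MeMgBr (2.3 equiv), CuI (10 mol %), THF, −10 °C → rt; I2, −10 °C
Reagents that add atoms: methylmagnesium bromide, C[Mg]Br; iodine, II
Why: Copper-catalysed anti-carbomagnesiation of the propargylic alkoxide delivers methyl to the proximal alkyne carbon through a five-membered magnesium chelate, and iodinolysis with retention gives the Z-iodide that fixes the later C2=C3 geometry.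

Step 6
Reactants: 9 (2Z)-3-iodo-2-methylprop-2-en-1-ol
Product: 10 tert-butyl{[(2Z)-3-iodo-2-methylprop-2-en-1-yl]oxy}dimethylsilane
Conditions: TBSCl, imidazole, CH2Cl2, 0 °C → rt
Reagents that add atoms: tert-butyldimethylsilyl chloride, CC(C)(C)[Si](C)(C)Cl
Why: Standard imidazole-promoted silylation of a primary allylic alcohol.

Step 7
Reactants: 10 tert-butyl{[(2Z)-3-iodo-2-methylprop-2-en-1-yl]oxy}dimethylsilane
Product: 12 (2Z)-4-(tert-butyldimethylsilyloxy)-3-methylbut-2-enal, via alkenyllithium 11 (not isolated)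
Conditions: t-BuLi (2 equiv), Et2O, −78 °C; DMF, −78 → −20 °C; AcOH, then H2O
Reagents that add atoms: N,N-dimethylformamide, CN(C)C=O
Why: Iodine–lithium exchange with retention of alkene geometry followed by Bouveault formylation should give the Z-enal, the alkenyllithium being kept at −78 °C to avoid 1,4-migration of silicon from oxygen to carbon.

Step 8
Reactants: 6 (5R)-2-methyl-5-(propan-2-yl)cyclopent-1-en-1-yl formate; 12 (2Z)-4-(tert-butyldimethylsilyloxy)-3-methylbut-2-enal
Product: 14 (2R,5R)-2-[(1R,2Z)-4-(tert-butyldimethylsilyloxy)-1-hydroxy-3-methylbut-2-en-1-yl]-2-methyl-5-(propan-2-yl)cyclopentan-1-one, via lithium enolate 13 (not isolated)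
Conditions: MeLi (2 equiv), THF, −78 → 0 °C (6 added to MeLi); 12, −78 °C; AcOH, −78 °C
Reagents that add atoms: none
Why: Cleavage of the enol ester with MeLi gives the tetrasubstituted lithium enolate regiospecifically, and its aldol addition through a Zimmerman–Traxler chair on the enolate face away from the C7 isopropyl group, with the alkenyl residue of the enal equatorial, should create C10 (methyl cis to isopropyl) and C1 (R, hydroxyl syn to the C10 methyl in the zigzag projection) in one operation.

Step 9
Reactants: 14 aldol adduct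
Product: 15 (2R,5R)-2-[(1R,2Z)-1,4-bis(tert-butyldimethylsilyloxy)-3-methylbut-2-en-1-yl]-2-methyl-5-(propan-2-yl)cyclopentan-1-one
Conditions: TBSOTf, 2,6-lutidine, CH2Cl2, −78 → 0 °C
Reagents that add atoms: tert-butyldimethylsilyl trifluoromethanesulfonate, CC(C)(C)[Si](C)(C)OS(=O)(=O)C(F)(F)F
Why: Silylation with the silyl triflate, which the neopentylic secondary alcohol requires; C10 carries no hydrogen, so β-elimination is not possible.

Step 10
Reactants: 15 bis-silyl ketone; 16 methyl phenyl sulfone
Product: 18 (1S,2R,5R)-2-[(1R,2Z)-1,4-bis(tert-butyldimethylsilyloxy)-3-methylbut-2-en-1-yl]-2-methyl-1-[(phenylsulfonyl)methyl]-5-(propan-2-yl)cyclopentan-1-ol, via lithiated sulfone 17 (not isolated)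
Conditions: 16, n-BuLi, THF, −78 °C; 15, CeCl3 (anhydrous), THF, −78 °C; AcOH, −78 °C
Reagents that add atoms: none
Why: CeCl3-mediated 1,2-addition of an α-sulfonyl carbanion to a ketone, which curbs enolisation at C7 and reversal; in the twist conformer with both large groups pseudoequatorial the C10 methyl is pseudoaxial on the β face, so the nucleophile should enter from the α face, anti to that methyl and to the C7 isopropyl group, giving the C6 hydroxyl cis to both.

Step 11
Reactants: 18 β-hydroxy sulfone bis-silyl ether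
Product: 19 (1S,2R,5R)-2-[(1R,2Z)-1-(tert-butyldimethylsilyloxy)-4-hydroxy-3-methylbut-2-en-1-yl]-2-methyl-1-[(phenylsulfonyl)methyl]-5-(propan-2-yl)cyclopentan-1-ol
Conditions: HF·pyridine, pyridine, THF, 0 °C
Reagents that add atoms: none
Why: Selective desilylation, the primary allylic silyl ether being cleaved much faster than the neopentylic secondary one.

Step 12
Reactants: 19 primary allylic alcohol
Product: 20 (1S,2R,5R)-2-[(1R,2Z)-1-(tert-butyldimethylsilyloxy)-4-chloro-3-methylbut-2-en-1-yl]-2-methyl-1-[(phenylsulfonyl)methyl]-5-(propan-2-yl)cyclopentan-1-ol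
Conditions: PPh3, Cl3CC(O)CCl3, CH2Cl2, 0 °C
Reagents that add atoms: hexachloroacetone, O=C(C(Cl)(Cl)Cl)C(Cl)(Cl)Cl
Why: Appel-type chlorination, in which chloride displaces the alkoxyphosphonium ion at the primary carbon by SN2 without allylic transposition or Z/E isomerisation, while the hindered tertiary alcohol does not react.

Step 13
Reactants: 20 Z-allylic chloride β-hydroxy sulfone
Product: 22 (3R,3aS,8R,8aR)-8-(tert-butyldimethylsilyloxy)-6,8a-dimethyl-4-(phenylsulfonyl)-3-(propan-2-yl)-1,2,3,3a,4,5,8,8a-octahydroazulen-3a-ol (configuration at C4 of the azulene, i.e. C5, not assigned), via dilithio dianion 21 (not isolated)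
Conditions: n-BuLi (2.1 equiv), THF (0.005 M), −78 °C; DMPU, −78 → −20 °C; AcOH
Reagents that add atoms: none
Why: The first equivalent of n-BuLi gives the tertiary lithium alkoxide and the second removes a C5 proton next to sulfur; on warming with DMPU the C5 carbanion displaces chloride at the primary allylic carbon C4 by SN2 and forms the C4–C5 bond. The closest known reaction type is the intramolecular alkylation of α-sulfonyl carbanions by allylic halides for carbocycle synthesis, here run on the dianion of a β-hydroxy sulfone. The seven-membered ring (C1–C6 and C10) closes in 7-exo-tet fashion, helped by the Z alkene and by the cis arrangement of the two arms on the cyclopentane, which hold C4 within reach of C5. The only new stereocentre, C5, is not controlled and need not be, since it becomes a methylene group in step 14; C1, C6, C7 and C10 are not touched. The step needs C-alkylation by SN2 in preference to SN2' attack at C2 (which would close a five-membered ring), to O-alkylation and to β-elimination: the soft, charge-delocalised carbanion prefers the open primary terminus over the alkene carbon next to neopentylic C1, the oxido group is a poor leaving group and a far weaker nucleophile than the carbanion, and high dilution suppresses intermolecular alkylation.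

Step 14
Reactants: 22 bicyclic C5 sulfone
Product: 23 (3R,3aS,8R,8aR)-8-(tert-butyldimethylsilyloxy)-6,8a-dimethyl-3-(propan-2-yl)-1,2,3,3a,4,5,8,8a-octahydroazulen-3a-ol
Conditions: 6% Na/Hg, Na2HPO4, MeOH–THF, −20 °C
Reagents that add atoms: none
Why: Reductive desulfonylation by electron transfer from sodium amalgam, in which the C5–S bond is cleaved and the carbanion is protonated, the phosphate buffer keeping the β-hydroxyl un-ionised so that Julia-type elimination is disfavoured, and the uncontrolled C5 centre becomes a methylene group.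

Step 15
Reactants: 23 bicyclic silyl ether
Product: 24 (3R,3aS,8R,8aR)-6,8a-dimethyl-3-(propan-2-yl)-1,2,3,3a,4,5,8,8a-octahydroazulene-3a,8-diol
Conditions: Bu4NF, THF, rt
Reagents that add atoms: none
Why: Fluoride-mediated cleavage of the remaining silyl ether; the alkene and the tertiary alcohol are inert.

Step 16
Reactants: 24 diol; 25 4-methoxybenzoyl chloride
Product: 26 (3R,3aS,8R,8aR)-3a-hydroxy-6,8a-dimethyl-3-(propan-2-yl)-1,2,3,3a,4,5,8,8a-octahydroazulen-8-yl 4-methoxybenzoate (target)
Conditions: 25, Et3N, DMAP (cat.), CH2Cl2, 0 °C → rt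
Reagents that add atoms: none
Why: DMAP-catalysed acylation (nucleophilic catalysis) of the secondary allylic alcohol, the ring-fusion tertiary alcohol being too hindered to react, with no stereocentre touched.

**Compound list**

1 | (S)-limonene | CC1=CC[C@@H](C(C)=C)CC1 | starting material
2 | (S)-p-menth-1-ene | CC1=CC[C@@H](C(C)C)CC1 | intermediate
3 | ozonide (1,2,4-trioxolane) of 2, not isolated | CC12OOC(C[C@@H](C(C)C)CC1)O2 | intermediate
4 | (3S)-6-oxo-3-(propan-2-yl)heptanal | CC(=O)CC[C@@H](CC=O)C(C)C | intermediate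
5 | (5R)-2-methyl-5-(propan-2-yl)cyclopent-1-ene-1-carbaldehyde | CC(C)[C@H]1CCC(C)=C1C=O | intermediate
6 | (5R)-2-methyl-5-(propan-2-yl)cyclopent-1-en-1-yl formate | CC(C)[C@H]1CCC(C)=C1OC=O | intermediate
7 | prop-2-yn-1-ol | C#CCO | starting material
8 | bromomagnesium (2Z)-3-(bromomagnesio)-2-methylprop-2-en-1-olate, not isolated | C/C(CO[Mg]Br)=C/[Mg]Br | intermediate
9 | (2Z)-3-iodo-2-methylprop-2-en-1-ol | C/C(CO)=C/I | intermediate
10 | tert-butyl{[(2Z)-3-iodo-2-methylprop-2-en-1-yl]oxy}dimethylsilane | C/C(CO[Si](C)(C)C(C)(C)C)=C/I | intermediate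
11 | [(1Z)-3-(tert-butyldimethylsilyloxy)-2-methylprop-1-en-1-yl]lithium, not isolated | C/C(CO[Si](C)(C)C(C)(C)C)=C/[Li] | intermediate
12 | (2Z)-4-(tert-butyldimethylsilyloxy)-3-methylbut-2-enal | C/C(CO[Si](C)(C)C(C)(C)C)=C/C=O | intermediate
13 | lithium (5R)-2-methyl-5-(propan-2-yl)cyclopent-1-en-1-olate, not isolated | CC(C)[C@H]1CCC(C)=C1O[Li] | intermediate
14 | (2R,5R)-2-[(1R,2Z)-4-(tert-butyldimethylsilyloxy)-1-hydroxy-3-methylbut-2-en-1-yl]-2-methyl-5-(propan-2-yl)cyclopentan-1-one | O[C@H](/C=C(/C)CO[Si](C)(C)C(C)(C)C)[C@@]1(C)CC[C@H](C(C)C)C1=O | intermediate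
15 | (2R,5R)-2-[(1R,2Z)-1,4-bis(tert-butyldimethylsilyloxy)-3-methylbut-2-en-1-yl]-2-methyl-5-(propan-2-yl)cyclopentan-1-one | CC(C)(C)[Si](C)(C)O[C@H](/C=C(/C)CO[Si](C)(C)C(C)(C)C)[C@@]1(C)CC[C@H](C(C)C)C1=O | intermediate
16 | methyl phenyl sulfone | CS(=O)(=O)c1ccccc1 | starting material
17 | [(phenylsulfonyl)methyl]lithium, not isolated | [Li]CS(=O)(=O)c1ccccc1 | intermediate
18 | (1S,2R,5R)-2-[(1R,2Z)-1,4-bis(tert-butyldimethylsilyloxy)-3-methylbut-2-en-1-yl]-2-methyl-1-[(phenylsulfonyl)methyl]-5-(propan-2-yl)cyclopentan-1-ol | CC(C)(C)[Si](C)(C)O[C@H](/C=C(/C)CO[Si](C)(C)C(C)(C)C)[C@@]1(C)CC[C@H](C(C)C)[C@@]1(O)CS(=O)(=O)c1ccccc1 | intermediate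
19 | (1S,2R,5R)-2-[(1R,2Z)-1-(tert-butyldimethylsilyloxy)-4-hydroxy-3-methylbut-2-en-1-yl]-2-methyl-1-[(phenylsulfonyl)methyl]-5-(propan-2-yl)cyclopentan-1-ol | CC(C)(C)[Si](C)(C)O[C@H](/C=C(/C)CO)[C@@]1(C)CC[C@H](C(C)C)[C@@]1(O)CS(=O)(=O)c1ccccc1 | intermediate
20 | (1S,2R,5R)-2-[(1R,2Z)-1-(tert-butyldimethylsilyloxy)-4-chloro-3-methylbut-2-en-1-yl]-2-methyl-1-[(phenylsulfonyl)methyl]-5-(propan-2-yl)cyclopentan-1-ol | CC(C)(C)[Si](C)(C)O[C@H](/C=C(/C)CCl)[C@@]1(C)CC[C@H](C(C)C)[C@@]1(O)CS(=O)(=O)c1ccccc1 | intermediate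
21 | dilithio derivative of 20 (lithium alkoxide at C6, lithium at C5 next to sulfur), not isolated | CC(C)(C)[Si](C)(C)O[C@H](/C=C(/C)CCl)[C@@]1(C)CC[C@H](C(C)C)[C@@]1(O[Li])C([Li])S(=O)(=O)c1ccccc1 | intermediate
22 | (3R,3aS,8R,8aR)-8-(tert-butyldimethylsilyloxy)-6,8a-dimethyl-4-(phenylsulfonyl)-3-(propan-2-yl)-1,2,3,3a,4,5,8,8a-octahydroazulen-3a-ol, C4 (= C5) unassigned | CC(C)(C)[Si](C)(C)O[C@@H]1C=C(C)CC(S(=O)(=O)c3ccccc3)[C@]2(O)[C@@H](C(C)C)CC[C@]12C | intermediate
23 | (3R,3aS,8R,8aR)-8-(tert-butyldimethylsilyloxy)-6,8a-dimethyl-3-(propan-2-yl)-1,2,3,3a,4,5,8,8a-octahydroazulen-3a-ol | CC(C)(C)[Si](C)(C)O[C@@H]1C=C(C)CC[C@]2(O)[C@@H](C(C)C)CC[C@]12C | intermediate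
24 | (3R,3aS,8R,8aR)-6,8a-dimethyl-3-(propan-2-yl)-1,2,3,3a,4,5,8,8a-octahydroazulene-3a,8-diol | O[C@@H]1C=C(C)CC[C@]2(O)[C@@H](C(C)C)CC[C@]12C | intermediate
25 | 4-methoxybenzoyl chloride | COc1ccc(cc1)C(Cl)=O | starting material
26 | (3R,3aS,8R,8aR)-3a-hydroxy-6,8a-dimethyl-3-(propan-2-yl)-1,2,3,3a,4,5,8,8a-octahydroazulen-8-yl 4-methoxybenzoate | COc1ccc(C(=O)O[C@@H]2C=C(C)CC[C@]3(O)[C@@H](C(C)C)CC[C@]23C)cc1 | target

**Step count**

Total: 16 steps (13 in the main line, 3 for the enal 12). Longest linear sequence: 13 steps, from 1 to 26 (steps 1–4 and 8–16).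

**Steps most likely to fail**

1. Step 13 (ring closure). The carbanion may attack C2 with allylic transposition and close a five-membered ring, the monolithium alkoxide may fragment by retro-addition before the second deprotonation, n-BuLi may attack the allylic chloride, or intermolecular alkylation may compete. The fallback forms the seven-membered ring by ring-closing metathesis at C2=C3; it sets out from 6 and rejoins the route at 23. Enolate 13, made from 6 as in step 8, is added to acrolein (THF, −78 °C) through the same chair to give (2R,5R)-2-[(1R)-1-hydroxyprop-2-en-1-yl]-2-methyl-5-(propan-2-yl)cyclopentan-1-one F1, which is silylated (TBSOTf, 2,6-lutidine) to its tert-butyldimethylsilyl ether F2. 3-Methylbut-3-en-1-ylmagnesium bromide F3, with CeCl3 in THF at −78 °C, should add to the ketone from the α face to give the diene (1S,2R,5R)-2-[(1R)-1-(tert-butyldimethylsilyloxy)prop-2-en-1-yl]-2-methyl-1-(3-methylbut-3-en-1-yl)-5-(propan-2-yl)cyclopentan-1-ol F4, which already holds the C4–C5 bridge. Ring-closing metathesis of F4 with the second-generation Grubbs catalyst (toluene, 80 °C) should then give 23 directly.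

2. Step 8 (aldol addition). Simple diastereoselection at C1 may be poor, the crowded aldolate may revert by retro-aldol cleavage, or the Z-enal may isomerise under the basic conditions.

3. Step 10 (sulfonylmethyl addition). The basic, stabilised carbanion may enolise the hindered ketone at C7, or the crowded tertiary alkoxide may revert, giving low conversion and erosion of configuration at C7. The fallback uses a non-stabilised sulfur nucleophile and adjusts the oxidation state afterwards; it sets out from 15 and rejoins at 18. (Phenylsulfanyl)methyllithium F5 (thioanisole, n-BuLi, DABCO, THF, 0 °C) should add irreversibly from the same α face to give (1S,2R,5R)-2-[(1R,2Z)-1,4-bis(tert-butyldimethylsilyloxy)-3-methylbut-2-en-1-yl]-2-methyl-1-[(phenylsulfanyl)methyl]-5-(propan-2-yl)cyclopentan-1-ol F6. Chemoselective oxidation at sulfur (30% H2O2, (NH4)6Mo7O24 cat., EtOH, 0 °C → rt), which spares the trisubstituted alkene and the silyl ethers, should then give 18.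

Further compounds
F1 | step 13 | (2R,5R)-2-[(1R)-1-hydroxyprop-2-en-1-yl]-2-methyl-5-(propan-2-yl)cyclopentan-1-one | O[C@H](C=C)[C@@]1(C)CC[C@H](C(C)C)C1=O
F2 | step 13 | (2R,5R)-2-[(1R)-1-(tert-butyldimethylsilyloxy)prop-2-en-1-yl]-2-methyl-5-(propan-2-yl)cyclopentan-1-one | CC(C)(C)[Si](C)(C)O[C@H](C=C)[C@@]1(C)CC[C@H](C(C)C)C1=O
F3 | step 13 | 3-methylbut-3-en-1-ylmagnesium bromide | C=C(C)CC[Mg]Br
F4 | step 13 | (1S,2R,5R)-2-[(1R)-1-(tert-butyldimethylsilyloxy)prop-2-en-1-yl]-2-methyl-1-(3-methylbut-3-en-1-yl)-5-(propan-2-yl)cyclopentan-1-ol | CC(C)(C)[Si](C)(C)O[C@H](C=C)[C@@]1(C)CC[C@H](C(C)C)[C@@]1(O)CCC(C)=C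
F5 | step 10 | (phenylsulfanyl)methyllithium | [Li]CSc1ccccc1
F6 | step 10 | (1S,2R,5R)-2-[(1R,2Z)-1,4-bis(tert-butyldimethylsilyloxy)-3-methylbut-2-en-1-yl]-2-methyl-1-[(phenylsulfanyl)methyl]-5-(propan-2-yl)cyclopentan-1-ol | CC(C)(C)[Si](C)(C)O[C@H](/C=C(/C)CO[Si](C)(C)C(C)(C)C)[C@@]1(C)CC[C@H](C(C)C)[C@@]1(O)CSc1ccccc1
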